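## The problem

Compound 15 is a 20-membered meta,para-cyclophane. Ring A is a 1,3,5-trisubstituted benzene carrying a hydroxyl, the ether oxygen and chain carbon C1. Ring B carries the ether oxygen at its C1, hydroxyls at C2 and C6, and chain carbon C12 at C4. The two rings are joined once through the diaryl ether oxygen and once through an unbranched chain C1–C12. There is no stereocentre, so no stereocontrol is needed and none is available to help; the difficulty is purely constitutional. Three tasks remain: an ether bond to a ring B carbon flanked by two oxygen substituents, two arene–sp3 arms, and the entropically costly closure of a large ring whose bridge has no functional group. Whatever functionality serves for the closure must therefore be erasable to methylene groups. The free phenols, above all the 2-aryloxyresorcinol unit of ring B, are electron-rich and easily oxidised, so they must stay masked until the last step. The enabling feature is the C7–C8 bond: C7 is ten bonds from the ether oxygen in either direction round the ring, so a straight C5–C10 segment built on a C6≡C7–C8≡C9 diyne lies opposite the bent C–O–C hinge. This bond also divides the chain into a seven-carbon arm on ring A and a five-carbon arm on ring B, and the three methylenes of the ring B arm are the allyl group of commercial phenol 1.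

## Retrosynthesis

**15 to 13.**
- Bonds cut: the three phenolic O–H groups are traced back to O–CH3 in the saturated macrocycle 13.
- Why this cut: methyl is preferred to benzyl or silyl because two methyl groups arrive with 1 and the third with 2, so no protection step is spent. Methyl ethers also tolerate hot base, organozinc and acetylide reagents, divalent copper and hydrogen.
- Gain: 13 is no simpler in skeleton but is far more robust than 15.
- Forward demand: a boron halide must cleave three sp3 C–O bonds, passing through borate 14. The diaryl ether offers the halide no sp3 carbon and should persist.

**13 to 12.**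
- Bonds cut: no skeletal bond. Eight hydrogens are removed from C6–C9 to reveal the conjugated diyne 12.
- Why this cut: it gives a featureless chain the retron of an alkyne–alkyne coupling. An alkene or a ketone in the bridge would point to closures that need differentiated ends.
- Forward demand: exhaustive hydrogenation only. Nothing else in 12 is reducible, since it holds no benzyl ether and no halide.

**12 to 11.**
- Bond cut: C7–C8, the sp–sp bond in the middle of the diyne, which opens the 20-membered ring to the acyclic bis-terminal alkyne 11.
- Against other positions in the chain: a C5–C8 diyne would be equally central but needs a four-carbon arm on ring B, for which no simple phenol exists.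
- Against other closing bonds: closing at the ether oxygen would push the most hindered bond formation into the high-dilution stage. Closing at an aryl–alkyl bond would need two different termini and a catalytic sp3–sp2 coupling at millimolar concentration.
- Against olefin metathesis: a closure at C10–C11 starting from 3 is the serious rival and is shorter. However, its allylarene terminus can migrate before closure, and the ring-contracted homologues would be hard to separate from 13 after hydrogenation. It is kept in reserve.
- Gain: the alkyne coupling is irreversible and cannot change the carbon count. Its two ends are alike, so they can be installed together.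
- Forward demand: ring closure must outrun chain growth.

**11 to 9 and 10.**
- Bonds cut: C5–C6 and C9–C10, each between a propargylic methylene and an alkyne carbon. This gives dibromide 9 and two equivalents of acetylide 10.
- Why this cut: no palladium step follows, so the alkynes can enter uncapped and both at once. Carrying silyl-capped alkynes through a cross-coupling would cost capping, uncapping and a separate side-chain synthesis.
- Gain: 9 contains only sp3 electrophiles of one kind.
- Forward demand: two clean SN2 displacements, without elimination and without alkylation of the product alkyne.

**9 to 8 to 6.**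
- Bonds cut: the two C–Br bonds go back to C–OH in diol 8, and these to the two terminal alkenes of diene 6 through bis-borane 7.
- Why this cut: radical hydrobromination of 6 would save a step, but it exposes electron-rich arenes and benzylic positions to bromine radicals and acid.
- Gain: 6 carries the same functional group at both ends, so every operation from 6 to 11 is two-directional.
- Forward demand: anti-Markovnikov regiochemistry at both alkenes.

**6 to 3 and 5 (from 4).**
- Bond cut: ring A carbon to C1.
- Why this cut: cuts further along the arm would call for benzylic metal chemistry, whereas this one uses the bromine left over from 2. A five-carbon alkenyl partner is chosen so that the ring A arm ends exactly as the allyl arm of ring B does.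
- Gain: zinc reagent 5 comes from commercial bromide 4 in the same flask.
- Forward demand: an sp3–sp2 coupling free of beta-hydride elimination and alkene migration.

**3 to 1 and 2.**
- Bond cut: the oxygen–ring A bond.
- Why this cut: the oxygen stays with ring B because the reverse polarity would need an electron-rich, doubly ortho-substituted aryl halide, the worst electrophile for C–O coupling. Dibromide 2 is symmetrical, so either bromine may react and the survivor is the handle for the next step.
- Gain: both precursors are commercial.
- Forward demand: coupling of a hindered phenoxide, a stop at mono-substitution, and an untouched allyl group.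

## Roads not taken

**Alternative 1:**
- Cut: the C3–C4 and C5–C6 bonds of ring B together with the macrocycle, so ring B is built rather than bought.
- Forward key step: the open-chain compound A1 carries a 1-methoxy-1,3-bis(silyloxy)butadiene on the ring A oxygen, bound at the diene C2, and an alk-2-ynoate at the far end of the twelve-carbon chain. It is heated in dilute solution. The nucleophilic diene terminus bonds to the chain-bearing alkyne carbon, methanol and the silyl groups are lost, and the macrocyclic resorcylate A2 results.
- Merits:
  - It forms two C–C bonds, an arene and the large ring in one operation.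
  - Its polarity-matched regiochemistry sets oxygen and chain para to each other.
  - The hindered ether is reduced to an early alkylation at an sp3 carbon.
  - The ring B hydroxyls emerge free.
- Weak points:
  - Beta-alkyl alkynoates are sluggish dienophiles, normally used concentrated and in excess, and a twelve-carbon tether gives little entropic help at millimolar dilution.
  - The moisture-sensitive ketene acetal of A1 would have to survive long heating.
  - The aryloxy group at the diene C2 disfavours the s-cis form.
  - A2 carries an ester that must be hydrolysed and decarboxylated, and the ring A methyl ether still has to go.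
  - The chain must still be attached to ring A by a separate C–C coupling.
- Comparison: in bonds formed per step this road is clearly superior. The chosen plan sets against it a closure of a known type, two purchased arenes, and intermediates that can all be stored and purified.

**Alternative 2:**
- Cut: the oxygen–ring A bond, with ring A disguised as a cyclohexenone.
- Forward key step: the phenoxide of the racemic chloroenone A3 adds to the chlorine-bearing enone carbon and expels chloride. This closes the ring to the vinylogous ester A4, whose single sp3 centre disappears on aromatisation.
- Merits:
  - The hindered C–O bond forms without metal under mild base.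
  - A caesium phenoxide closing onto a soft electrophile is a good macrocyclisation, probably as efficient as the copper coupling and free of stoichiometric metal.
  - The ring A hydroxyl emerges unprotected.
- Weak points:
  - A3 needs a 5-alkylcyclohexane-1,3-dione built at the end of a twelve-carbon chain that already bears ring B. That is a multistep ring construction on top of the chain assembly, with a free or temporarily masked phenol carried along.
  - A4 is a vinylogous ester with an aryloxide leaving group, so it is open to hydrolysis and exchange.
  - Its dehydrogenation must oxidise one ring beside an electron-rich trialkoxyarene, which rules out halogenation–elimination methods.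
- Comparison: in the closure itself this road is at least equal. The chosen plan answers with a shorter preparation of its seco compound, and with a post-closure sequence of hydrogenation and ether cleavage that carries little risk.

**Alternative 3:**
- Cut: four C–C bonds of ring A and the macrocycle.
- Forward key step: the diazoketone A5 carries an alpha-methylene group at one chain end and the ethynyl ether of ring B at the other. It is irradiated and then heated in dilute solution. Wolff rearrangement gives a vinylketene, which undergoes [2+2] addition to the ynol ether. The cyclobutenone then opens in a 4-pi process and recloses in a 6-pi process to give phenol A6.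
- Merits:
  - The 1,3,5-pattern of ring A follows from the mechanism.
  - No hindered Ullmann coupling is needed.
  - A6 is one ether cleavage from 15, with one methyl group fewer to remove than in 13.
- Weak points:
  - The ketene–alkyne step is a bimolecular trapping of a short-lived species, normally run concentrated with excess alkyne. As a macrocyclic event at high dilution it has no precedent, and the ketene has faster outlets in dimerisation and capture by traces of nucleophile.
  - A5 combines a diazoketone, an enone and an ynol ether, three sensitive groups that must be installed late on a long chain.
- Comparison: this road is better in endgame economy and elegance. The chosen plan offers a closure whose reacting partners are persistent rather than transient, so slow addition can enforce the intramolecular path.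

Key step: step 6

Assumption: the 20-membered ring is taken to be conformationally mobile, so no atropisomerism has to be controlled. Chain carbons are numbered C1 (on ring A) to C12 (on ring B) throughout.

## Route

Step 1
Reactants: 1 4-allyl-2,6-dimethoxyphenol; 2 3,5-dibromoanisole (3 equiv)
Product: 3 5-allyl-2-(3-bromo-5-methoxyphenoxy)-1,3-dimethoxybenzene
Conditions: CuI (10 mol %), picolinic acid (20 mol %), K3PO4, DMSO, 90 °C, Ar
Reagents that add atoms: none
Why: Ligand-accelerated Ullmann diaryl ether synthesis; the CuI–picolinic acid system is suited to phenols with two ortho substituents, and the excess of symmetrical 2 (recoverable) should hold the reaction at mono-substitution. K3PO4 should be too weak a base to move the allyl double bond into conjugation.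

Step 2
Reactants: 3 5-allyl-2-(3-bromo-5-methoxyphenoxy)-1,3-dimethoxybenzene; 4 5-bromopent-1-ene
Product: 6 5-allyl-1,3-dimethoxy-2-[3-methoxy-5-(pent-4-en-1-yl)phenoxy]benzene, via pent-4-en-1-ylzinc bromide 5 (not isolated)
Conditions: 4, Zn dust, LiCl, THF, 50 °C; then 3, Pd(OAc)2 (2 mol %), SPhos (4 mol %), THF, rt to 45 °C
Reagents that add atoms: zinc, [Zn] (the metal of 5 only; none of it stays in 6)
Why: Negishi sp3–sp2 coupling after LiCl-assisted zinc insertion into the primary bromide; the unhindered aryl bromide adds readily to zerovalent palladium and transmetalation from zinc is much faster than Heck insertion. The bulky biaryl phosphine speeds reductive elimination ahead of beta-hydride elimination, so both terminal alkenes should remain spectators.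

Step 3
Reactants: 6 5-allyl-1,3-dimethoxy-2-[3-methoxy-5-(pent-4-en-1-yl)phenoxy]benzene
Product: 8 5-{3-[4-(3-hydroxypropyl)-2,6-dimethoxyphenoxy]-5-methoxyphenyl}pentan-1-ol, via bis(B-alkyl-9-BBN) adduct 7 (not isolated)
Conditions: 9-BBN (2.6 equiv), THF, 0 °C to rt; then 3 M NaOH, 30% H2O2, 0 °C to rt
Reagents that add atoms: hydrogen peroxide, OO (both hydroxyl oxygens of 8); 9-borabicyclo[3.3.1]nonane, B1C2CCCC1CCC2 (the boron bicycles of 7 only)
Why: Two-directional hydroboration–oxidation; the bulky dialkylborane places boron on the terminal carbon of both monosubstituted alkenes and alkaline peroxide exchanges boron for hydroxyl. Aryl ethers are inert to both reagents.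

Step 4
Reactants: 8 5-{3-[4-(3-hydroxypropyl)-2,6-dimethoxyphenoxy]-5-methoxyphenyl}pentan-1-ol
Product: 9 2-[3-(5-bromopentyl)-5-methoxyphenoxy]-5-(3-bromopropyl)-1,3-dimethoxybenzene
Conditions: CBr4, PPh3, CH2Cl2, 0 °C to rt
Reagents that add atoms: carbon tetrabromide, BrC(Br)(Br)Br
Why: Double Appel bromination; both primary alcohols are activated as alkoxyphosphonium ions and displaced by bromide under neutral conditions. No free electrophilic bromine is present, so the activated arenes are not attacked.

Step 5
Reactants: 9 2-[3-(5-bromopentyl)-5-methoxyphenoxy]-5-(3-bromopropyl)-1,3-dimethoxybenzene; 10 lithium acetylide–ethylenediamine complex (4 equiv)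
Product: 11 1-(hept-6-yn-1-yl)-3-[2,6-dimethoxy-4-(pent-4-yn-1-yl)phenoxy]-5-methoxybenzene
Conditions: DMSO–THF 3:1, 0 °C to rt
Reagents that add atoms: none
Why: Double SN2 alkylation of acetylide by unhindered primary bromides in a dipolar aprotic medium, the standard route from 1-bromoalkanes to terminal alkynes; it forms C5–C6 and C9–C10 in one operation. The excess of 10 keeps the product alkynes from competing as nucleophiles.

Step 6
Reactants: 11 1-(hept-6-yn-1-yl)-3-[2,6-dimethoxy-4-(pent-4-yn-1-yl)phenoxy]-5-methoxybenzene
Product: 12 macrocyclic C6–C9 diyne trimethyl ether (1^5,3^2,3^6-trimethoxy-2-oxa-1(1,3),3(1,4)-dibenzenacyclopentadecaphane-7,9-diyne)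
Conditions: Cu(OAc)2 (10 equiv), pyridine–MeCN 1:4, 70 °C, 11 added by syringe pump over 16 h (final ca. 1 mM), Ar
Reagents that add atoms: none
Why: Eglinton variant of the Glaser coupling, the classical way to close alpha,omega-diynes to macrocyclic 1,3-diynes. Each terminal alkyne is pi-bound by copper, deprotonated by pyridine or acetate and held as a copper acetylide; two acetylides gathered on a dinuclear copper core are oxidised by divalent copper and the C7–C8 bond is expelled, two Cu(OAc)2 per ring ending as CuOAc and AcOH. Both carbons that join are nucleophilic, so the ends need no differentiation and every intramolecular encounter gives the same product 12. The one ring closed is the 20-membered ring, formed end to end between two sp termini so that both triple bonds finish endocyclic; no pi bond is attacked, so no exo or endo question arises. No stereocentre is created. The selectivity needed is ring closure over chain growth: slow addition into a large excess of the copper salt keeps free 11 at a very low stationary concentration and converts each molecule before the next arrives. The substrate helps because the bent C–O–C hinge and the meta linkage of ring A point both arms to the same side, and the straight C5–C10 segment comes to lie opposite the oxygen with five and three methylenes to take up the curvature. The methyl ethers keep the arenes out of phenoxyl radical chemistry, and 12, having no terminal C–H left, cannot couple further.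

Step 7
Reactants: 12 macrocyclic C6–C9 diyne trimethyl ether
Product: 13 saturated macrocycle trimethyl ether (1^5,3^2,3^6-trimethoxy-2-oxa-1(1,3),3(1,4)-dibenzenacyclopentadecaphane)
Conditions: H2 (1 atm), 10% Pd/C, EtOAc–EtOH, rt
Reagents that add atoms: none
Why: Exhaustive heterogeneous hydrogenation; four equivalents of hydrogen turn C6–C9 into methylenes and leave the plain twelve-carbon bridge. Aryl methyl ethers and the diaryl ether are not hydrogenolysed under these conditions.

Step 8
Reactants: 13 saturated macrocycle trimethyl ether
Product: 15 target CNP0314249.0 (2-oxa-1(1,3),3(1,4)-dibenzenacyclopentadecaphane-1^5,3^2,3^6-triol), via tris(dibromoboryl) ether 14 (not isolated)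
Conditions: BBr3 (6 equiv), CH2Cl2, −78 °C to rt; then H2O, 0 °C, work-up under Ar
Reagents that add atoms: boron tribromide, BrB(Br)Br (boron and bromine of 14 only; none of it stays in 15)
Why: Lewis acid mediated cleavage of aryl methyl ethers; boron binds each methoxy oxygen and bromide attacks the methyl carbon, after which water hydrolyses the aryl borates. The diaryl ether has no sp3 carbon for bromide to attack and should survive; air is excluded during work-up because ring B of 15 is easily oxidised.

## Compound list

1 | 4-allyl-2,6-dimethoxyphenol | C=CCc1cc(OC)c(O)c(OC)c1 | starting material
2 | 3,5-dibromoanisole | COc1cc(Br)cc(Br)c1 | starting material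
3 | 5-allyl-2-(3-bromo-5-methoxyphenoxy)-1,3-dimethoxybenzene | C=CCc1cc(OC)c(Oc2cc(Br)cc(OC)c2)c(OC)c1 | intermediate
4 | 5-bromopent-1-ene | C=CCCCBr | starting material
5 | pent-4-en-1-ylzinc bromide | C=CCCC[Zn]Br | intermediate
6 | 5-allyl-1,3-dimethoxy-2-[3-methoxy-5-(pent-4-en-1-yl)phenoxy]benzene | C=CCCCc1cc(OC)cc(Oc2c(OC)cc(CC=C)cc2OC)c1 | intermediate
7 | bis(9-borabicyclo[3.3.1]nonan-9-yl) adduct of 6, boron on the terminal carbon of each arm | COc1cc(CCCCCB2C3CCCC2CCC3)cc(Oc2c(OC)cc(CCCB3C4CCCC3CCC4)cc2OC)c1 | intermediate
8 | 5-{3-[4-(3-hydroxypropyl)-2,6-dimethoxyphenoxy]-5-methoxyphenyl}pentan-1-ol | COc1cc(CCCCCO)cc(Oc2c(OC)cc(CCCO)cc2OC)c1 | intermediate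
9 | 2-[3-(5-bromopentyl)-5-methoxyphenoxy]-5-(3-bromopropyl)-1,3-dimethoxybenzene | COc1cc(CCCCCBr)cc(Oc2c(OC)cc(CCCBr)cc2OC)c1 | intermediate
10 | lithium acetylide–ethylenediamine complex | [Li+].[C-]#C.NCCN | starting material
11 | 1-(hept-6-yn-1-yl)-3-[2,6-dimethoxy-4-(pent-4-yn-1-yl)phenoxy]-5-methoxybenzene | C#CCCCCCc1cc(OC)cc(Oc2c(OC)cc(CCCC#C)cc2OC)c1 | intermediate
12 | 1^5,3^2,3^6-trimethoxy-2-oxa-1(1,3),3(1,4)-dibenzenacyclopentadecaphane-7,9-diyne (chain C6–C9 diyne) | COc1cc2cc(c1)Oc1c(OC)cc(cc1OC)CCCC#CC#CCCCCC2 | intermediate
13 | 1^5,3^2,3^6-trimethoxy-2-oxa-1(1,3),3(1,4)-dibenzenacyclopentadecaphane | COc1cc2cc(c1)Oc1c(OC)cc(cc1OC)CCCCCCCCCCCC2 | intermediate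
14 | tris(dibromoboryl) ether of 15 | BrB(Br)Oc1cc2cc(c1)Oc1c(OB(Br)Br)cc(cc1OB(Br)Br)CCCCCCCCCCCC2 | intermediate
15 | 2-oxa-1(1,3),3(1,4)-dibenzenacyclopentadecaphane-1^5,3^2,3^6-triol (CNP0314249.0; no stereocentre) | Oc1cc2cc(c1)Oc1c(O)cc(cc1O)CCCCCCCCCCCC2 | target

## Step count and risks

Total step count: 8. Longest linear sequence: 8 (steps 1 to 8; zinc reagent 5 is made in the flask of step 2).

**Step 6 (key step).**
- Risk: chain growth by intermolecular coupling may outrun ring closure. The flexible arms of 11 seldom present their ends together, and the coupling is irreversible, so every intermolecular event is lost for good. Long exposure to hot divalent copper may also slowly degrade the electron-rich arenes.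
- Fallback: it leaves the route at 3 and rejoins it at 13. Commercial 11-bromoundec-1-ene is converted with zinc and LiCl, as in step 2, into undec-10-en-1-ylzinc bromide F1. This is coupled with 3 under the same Negishi conditions to give the diene 5-allyl-1,3-dimethoxy-2-[3-methoxy-5-(undec-10-en-1-yl)phenoxy]benzene F2. Ring-closing metathesis follows with the second-generation Grubbs catalyst in dilute toluene, with 1,4-benzoquinone added against hydride-induced double bond migration. It gives the 20-membered C10–C11 cycloalkene F3 as an E/Z mixture with loss of ethene, and hydrogenation as in step 7 gives 13.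
- Why it differs: this closure is reversible, so oligomers can re-enter the ring–chain equilibrium at high dilution. It is shorter than the main line. It is held in reserve because migration of the allylarene double bond before closure would change the ring size by one carbon, a drift the diyne closure excludes.

**Step 1.**
- Risk:
  - The doubly ortho-substituted phenoxide may couple slowly.
  - The remaining bromide of the product may react a second time.
  - The allyl group may migrate on prolonged heating with base.
  - The electron-rich phenol may be lost by oxidation if air enters.
- Fallback: it sets out from 1 and returns at 3. Commercial 1-bromo-3-iodo-5-methoxybenzene is oxidised with mCPBA and TsOH in MeCN, and the iodane is captured with 1,3,5-trimethoxybenzene to give (3-bromo-5-methoxyphenyl)(2,4,6-trimethoxyphenyl)iodonium tosylate F4. The potassium phenoxide of 1 (KOtBu, THF, 0 °C) is then arylated by F4 at room temperature.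
- Why it differs: this is a metal-free ligand coupling on iodine that tolerates hindered phenoxides. The electron-rich trimethoxyphenyl group stays on iodine as the dummy ligand, only one aryl–oxygen bond can form, and no heating is needed.

**Step 2.**
- Risk: zinc insertion may be incomplete. Palladium hydride, formed by occasional beta-hydride elimination, may move either terminal double bond inward, above all the allyl group into conjugation with ring B. That would spoil the regiochemistry of step 3.
- Fallback: it sets out from 3 and returns at 8, using no alkylmetal coupling. Hydroboration of 3 with 9-BBN gives the B-alkyl-9-BBN adduct F5, which alkaline peroxide converts into 3-[4-(3-bromo-5-methoxyphenoxy)-3,5-dimethoxyphenyl]propan-1-ol F6. Sonogashira coupling of F6 with pent-4-yn-1-ol (PdCl2(PPh3)2, CuI, Et3N, 70 °C) gives 5-{3-[4-(3-hydroxypropyl)-2,6-dimethoxyphenoxy]-5-methoxyphenyl}pent-4-yn-1-ol F7. Hydrogenation over Pd/C then gives diol 8.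

**Step 5.**
- Risk: proton exchange between the first-formed terminal alkyne and excess acetylide, followed by alkylation of that alkyne by a second bromide, would link chains. Elimination at the primary bromides and base-induced migration of the triple bond are lesser risks.
- Fallback: it sets out from 9 and returns at 11, using a capped nucleophile. Ethynyltrimethylsilane is deprotonated with n-BuLi to lithium (trimethylsilyl)acetylide F8. This displaces both bromides of 9 in THF–DMPU to give the bis(trimethylsilyl)alkyne F9, in which no acidic alkyne hydrogen is ever exposed to strong base. K2CO3 in MeOH then removes both silyl groups to give 11.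

## Further compounds

F1 | step 6 | undec-10-en-1-ylzinc bromide | C=CCCCCCCCCC[Zn]Br
F2 | step 6 | 5-allyl-1,3-dimethoxy-2-[3-methoxy-5-(undec-10-en-1-yl)phenoxy]benzene | C=CCCCCCCCCCc1cc(OC)cc(Oc2c(OC)cc(CC=C)cc2OC)c1
F3 | step 6 | 1^5,3^2,3^6-trimethoxy-2-oxa-1(1,3),3(1,4)-dibenzenacyclopentadecaphan-5-ene (chain C10–C11 alkene, E/Z mixture) | COc1cc2cc(c1)Oc1c(OC)cc(cc1OC)CC=CCCCCCCCCC2
F4 | step 1 | (3-bromo-5-methoxyphenyl)(2,4,6-trimethoxyphenyl)iodonium 4-methylbenzenesulfonate | COc1cc(Br)cc([I+]c2c(OC)cc(OC)cc2OC)c1.Cc1ccc(cc1)S(=O)(=O)[O-]
F5 | step 2 | 9-{3-[4-(3-bromo-5-methoxyphenoxy)-3,5-dimethoxyphenyl]propyl}-9-borabicyclo[3.3.1]nonane | COc1cc(Br)cc(Oc2c(OC)cc(CCCB3C4CCCC3CCC4)cc2OC)c1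
F6 | step 2 | 3-[4-(3-bromo-5-methoxyphenoxy)-3,5-dimethoxyphenyl]propan-1-ol | COc1cc(Br)cc(Oc2c(OC)cc(CCCO)cc2OC)c1
F7 | step 2 | 5-{3-[4-(3-hydroxypropyl)-2,6-dimethoxyphenoxy]-5-methoxyphenyl}pent-4-yn-1-ol | COc1cc(C#CCCCO)cc(Oc2c(OC)cc(CCCO)cc2OC)c1
F8 | step 5 | lithium (trimethylsilyl)acetylide | [Li+].[C-]#C[Si](C)(C)C
F9 | step 5 | 1-[7-(trimethylsilyl)hept-6-yn-1-yl]-3-{2,6-dimethoxy-4-[5-(trimethylsilyl)pent-4-yn-1-yl]phenoxy}-5-methoxybenzene | COc1cc(CCCCCC#C[Si](C)(C)C)cc(Oc2c(OC)cc(CCCC#C[Si](C)(C)C)cc2OC)c1
A1 | alternative 1 | methyl 15-(3-{[1-methoxy-1,3-bis(trimethylsilyloxy)buta-1,3-dien-2-yl]oxy}-5-methoxyphenyl)pentadec-2-ynoate (ketene acetal geometry undefined) | COC(=O)C#CCCCCCCCCCCCCc1cc(OC)cc(OC(C(=C)O[Si](C)(C)C)=C(OC)O[Si](C)(C)C)c1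
A2 | alternative 1 | macrocyclic methyl 3-aryloxy-2,4-dihydroxy-6-alkylbenzoate (ring A methyl ether) | COC(=O)c1c(O)c2c(O)cc1CCCCCCCCCCCCc1cc(OC)cc(O2)c1
A3 | alternative 2 | racemic 3-chloro-5-[12-(4-hydroxy-3,5-dimethoxyphenyl)dodecyl]cyclohex-2-en-1-one | O=C1C=C(Cl)CC(C1)CCCCCCCCCCCCc1cc(OC)c(O)c(OC)c1
A4 | alternative 2 | racemic macrocyclic 3-aryloxycyclohex-2-en-1-one | O=C1C=C2CC(C1)CCCCCCCCCCCCc1cc(OC)c(O2)c(OC)c1
A5 | alternative 3 | 1-diazo-15-[4-(ethynyloxy)-3,5-dimethoxyphenyl]-3-methylidenepentadecan-2-one | [N-]=[N+]=CC(=O)C(=C)CCCCCCCCCCCCc1cc(OC)c(OC#C)c(OC)c1
A6 | alternative 3 | ring B dimethyl ether of 15 (ring A phenol free) | Oc1cc2cc(c1)Oc1c(OC)cc(cc1OC)CCCCCCCCCCCC2
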